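## Structural features

The target 27 is a (2S)-5,7-dihydroxyflavanone: the phloroglucinol-type ring A is fused to the pyranone ring C, and C2 carries arene ring B through C1'. Ring B is 1,3,4,5-tetrasubstituted: the C4' oxygen belongs to the 2,2-dimethylpyran ring D fused across C3'–C4', and C5' carries a prenyl group, so both carbons ortho to the C4' oxygen bear a five-carbon unit. Ring D holds the adjacent stereocentres C3'' and C4'' as a cis-diol (3''S,4''S, both hydroxyls on one face), whereas C2 is separated from them by the whole of ring B and must be set independently under reagent control. The fragile points are: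
- the C2–O1 bond (benzylic, para to the C4' oxygen, β to the ketone), which opens to the chalcone under base and then loses the C2 configuration;
- the C4'' hydroxyl (benzylic, ortho to an ether oxygen), which ionises in strong acid;
- the prenyl alkene, which is sensitive to acid and to electrophilic oxidants.

The real difficulty is twofold: oxygenating C3''/C4'' cis and in one absolute sense while a second, isolated alkene is present, and closing ring C with a defined C2 without passing through the chalcone. The key step uses the hidden symmetry of ring B: ring D plus the C5' prenyl group is a 3,5-diprenyl-4-hydroxyphenyl unit in which one prenyl group has been oxidised onto O4', so hydride removal at C4'' and O1''–C2'' closure differentiate two equivalent prenyl groups of 6. The precursor 6, the product 8 and the configuration of the target (2S,3''S,4''S) were checked against the target SMILES and needed no correction.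

## Logic of the disconnections

**27 ⇒ 26.** No skeletal bond is cut; the two aryl O–CH2OMe bonds on ring A and the two acetal C–O bonds on ring D are restored. The three masks are all acetals, so one acid treatment removes them together. The demand is an acid mild enough to leave the C4''–O and C2–O1 benzylic bonds and the prenyl alkene alone.

**26 ⇒ 15 + 22.** The bonds O1–C8a and C4–C4a are cut, which removes ring C and separates ring A as an aryne equivalent. The C2–O1 bond is not part of the cut, so the C2 configuration can be set beforehand in an open-chain compound and carried through without a chalcone intermediate. The demand is that the oxygen of 15 adds to the aryne carbon remote from the flanking alkoxy group and that the resulting aryl anion acylates faster than it is protonated.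

**15 ⇒ 13 + 14.** The C2–C3 bond is cut as an acetate aldol. This reduces the problem to an aryl aldehyde and a two-carbon ester unit. The demand is catalyst control of the new carbinol centre, because the ring D stereocentres are too remote to help.

**22 ⇒ 18 ⇒ 17 ⇒ 16.** The C–Si and O–S bonds, then the C–Br bond, then two O–CH2 bonds are removed, leading back to the symmetric triol. The demand is bromination ortho to the free hydroxyl and a clean O→C silyl shift.

**13 ⇒ 12 ⇒ 11 ⇒ 9 ⇒ 8.** The acetal, the carbonate and finally both C–O bonds at C3'' and C4'' are removed, leading back to the chromene alkene. The cis-diol is traced to an epoxide opened with overall retention, and the epoxide to the only cis-disubstituted conjugated alkene in 8. The demand is an oxidant that prefers this alkene to the prenyl alkene and one enantioface of it.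

**8 ⇒ 6 (key).** The O1''–C2'' bond is cut and the C3''=C4'' unsaturation is returned to a saturated benzylic CH2. Ring D disappears and the molecule becomes C2-symmetric about the C1'–C4' axis. The demand is that exactly one of the two equivalent prenyl groups is oxidised.

**6 ⇒ 5 ⇒ 2 + 3; 2 ⇒ 1.** The two aryl–CH2 bonds at C3' and C5' are cut, leading to a dibromide and a prenyl-tin reagent. Both bonds are made in one operation on a commercial arene. The demand is coupling at the unsubstituted terminus of the prenyl group and a phenol mask that survives palladium catalysis.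

## Other disconnections considered

**Alternative 1:** The cut is the C3=C4 bond of ring C at the enol ether oxidation level. The second-generation Grubbs catalyst RuCl2(PCy3)(H2IMes)(=CHPh) would join the vinyl group on C2 of the (S)-configured allyl aryl ether A2 to the silyl enol ether of its ring A acetyl group, closing ring C as the 4-silyloxy-2H-chromene A1; mild desilylation would then give 26.
- In its favour: enol ether–alkene ring-closing metathesis is an established ring closure under neutral conditions, and it avoids both the free β-alkoxide and the aryl anion of the chosen annulation. On the certainty of the ring-closing event itself this alternative is the better of the two.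
- Against it here: the prenyl group is itself a metathesis substrate and could be truncated or scrambled by the propagating ruthenium methylidene. A2 is a benzylic and allylic aryl ether that may ionise or undergo aromatic Claisen rearrangement at the temperatures a hindered enol ether needs. A1, a 2-aryl-2H-chromene, could lose its C2 configuration by reversible electrocyclic ring opening. Making A2 as one diastereomer requires an asymmetric O-allylation of a hindered, hydrogen-bonded ortho-acylphenol.
- Comparison: in structure both plans share the chemistry up to 13 and differ only in which ring C bonds are made last. In mechanism a metal-carbene [2+2] sequence replaces a polar aryne addition and acyl substitution. In step economy the alternative needs vinylation or allylic substitution, enol silylation, metathesis and hydrolysis, about two steps more than aldol plus annulation.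

**Alternative 2:** The cut is C3''–C4'' of ring D. A chiral aminoindanol-derived triazolium carbene would turn the aryl aldehyde of the dialdehyde A4 into an acyl anion equivalent that adds to the tethered α-aryloxy aldehyde, closing ring D as the (3R)-3-hydroxychroman-4-one A3, whose C3'' has the arrangement of the target.
- In its favour: both ring D oxygens arrive without any alkene oxidation, so the question of oxidising the chromene alkene beside the prenyl alkene never arises; on that point the alternative is better than the chosen plan. The aryl chloride of A3 could also feed a known asymmetric conjugate arylation of a chromone acceptor, a better-precedented way to C2 than the annulation proposed here.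
- Against it: the symmetry of ring B is not used, so the formyl group, the prenyl group, the chloride and the hindered tertiary aryl ether of A4 must be installed one after the other. A3 is a secondary α-ketol whose C3'' centre can enolise or undergo acyloin isomerisation under the basic carbene conditions. The C4'' ketone still has to be reduced cis to the C3'' hydroxyl, and the chloride has to be exchanged before ring C can be built.
- Comparison: in mechanism an umpolung C–C bond formation replaces a pericyclic C–O bond formation, and C3'' is set by the carbene catalyst instead of by epoxidation. In step economy the ring D sequence is judged two to four steps longer than steps 1 to 8 of the chosen plan; in convergence of the endgame the two are equal.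

**Alternative 3:** The cut is C2–C3 of ring C. Rh2(PTTL)4 (dirhodium tetrakis[N-phthaloyl-tert-leucinate]) of the appropriate hand would turn the diazoketone A6 into a rhodium carbene at C3 that inserts into one diastereotopic C–H bond of the O1–CH2–aryl group, closing ring C and setting C2 in the same step to give the silyl-protected flavanone A5.
- In its favour: ring closure and stereocentre formation are one catalytic step at the final oxidation level. The C–H bond is activated three times over (benzylic, next to oxygen, on a para-alkoxy arene), and no basic intermediate threatens the flavanone. A6 would come from 13 by reduction, etherification and diazo transfer, so in step count this alternative is the equal of the chosen endgame.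
- Against it: the carbene of an acceptor-only diazoketone is very reactive and can attack the lone pair of O1 instead, giving an oxonium ylide whose 1,2-benzyl shift leads to a benzofuranone skeleton. Insertion here forms a six-membered ring where five-membered closure is the usual preference. Discrimination of two geminal hydrogens by such carbenes is often modest. The prenyl alkene and the electron-rich arenes are open to cyclopropanation and ring expansion, and the two silyl ethers of A5 must be removed with fluoride without opening ring C.
- Comparison: in structure the two plans are equally convergent. In mechanism a C–H insertion of an electrophilic carbene replaces nucleophilic addition to an aryne. The stereocentre would arise in the ring closure instead of before it, which makes its control less separable from ring formation than in the chosen plan.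

Key step: step 4

Assumption (step 9): the (S)-binaphthyl ligand of the titanium aldol catalyst is taken to direct the ketene acetal to the Si face of 13 and so to give the (3S)-carbinol; the sense is to be confirmed on the first batch and the (R)-ligand used if it proves the reverse.

## Route

Step 1
Reactants: 1 3,5-dibromo-4-hydroxybenzaldehyde
Product: 2 2,6-dibromo-4-formylphenyl acetate
Conditions: Ac2O, Et3N, DMAP (cat.), CH2Cl2, 0 °C → rt
Reagents that add atoms: acetic anhydride, CC(=O)OC(C)=O
Why: O-Acylation of the acidic 2,6-dibromophenol; the acetate removes the free phenoxide, which would slow oxidative addition and bind palladium in the next step.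

Step 2
Reactants: 2 2,6-dibromo-4-formylphenyl acetate; 3 tributyl(3-methylbut-2-enyl)stannane
Product: 5 4-formyl-2,6-bis(3-methylbut-2-enyl)phenyl acetate, via monoprenylated bromide 4 (not isolated)
Conditions: 3 (2.5 equiv), Pd(PPh3)4 (5 mol %), DMF, 95 °C, degassed; aq. KF work-up
Reagents that add atoms: none
Why: Twofold Migita–Kosugi–Stille coupling: zerovalent palladium inserts into each electron-poor C–Br bond, the prenyl group is transferred from tin and reductive elimination at the unsubstituted CH2 terminus should give the linear prenyl arene; formyl and acetoxy groups are inert to these neutral conditions. The first coupling gives 4, which reacts on in the same flask.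

Step 3
Reactants: 5 4-formyl-2,6-bis(3-methylbut-2-enyl)phenyl acetate
Product: 6 4-hydroxy-3,5-bis(3-methylbut-2-enyl)benzaldehyde
Conditions: K2CO3, MeOH, 0 °C → rt; aq. NH4Cl work-up
Reagents that add atoms: none
Why: Base-catalysed methanolysis of the aryl acetate; the work-up is kept near neutral so that the phenol does not add across a prenyl double bond.

Step 4
Reactants: 6 4-hydroxy-3,5-bis(3-methylbut-2-enyl)benzaldehyde
Product: 8 2,2-dimethyl-8-(3-methylbut-2-enyl)-2H-chromene-6-carbaldehyde, via vinyl ortho-quinone methide 7 (not isolated)
Conditions: DDQ (2,3-dichloro-5,6-dicyano-1,4-benzoquinone, 10 mol %), 2,6-lutidine (2.2 equiv), nBu4NBF4 (0.1 M), MeCN, 60 °C; divided cell, graphite-felt anode (+0.9 V vs Ag/AgCl), Pt cathode, AcOH in the catholyte, ca. 2.1 F/mol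
Reagents that add atoms: none
Why: DDQ abstracts hydride from one of the two equivalent benzylic and allylic CH2 groups ortho to the phenol (C4''), and loss of the phenolic proton gives the vinyl ortho-quinone methide 7 (O=C4'–C3'=C4''–C3''=C2''); a para-quinone methide cannot form because the para position carries the formyl group. Compound 7 closes ring D by a thermal, disrotatory oxa-6π electrocyclisation that forms O1''–C2'' and restores the aromatic sextet, which is the driving force. The reduced quinone, deprotonated by 2,6-lutidine, should be re-oxidised at the graphite anode at a potential well below that of 6 or 8, so that a catalytic amount of DDQ suffices while hydrogen is evolved at the cathode. The closest known reaction type is the stoichiometric DDQ dehydrogenative cyclisation of ortho-prenylphenols to 2,2-dimethyl-2H-chromenes; anodic turnover of DDQ is an established way of running DDQ dehydrogenations catalytically and is here only a change of terminal oxidant. No stereocentre is formed. The step needs mono- and not bis-cyclisation, and the substrate secures this: there is only one phenolic oxygen, and once it is an ether the second prenyl group can no longer give a quinone methide; site selectivity does not arise because the two prenyl groups are homotopic. The formyl group is not attacked by DDQ and, by lowering the electron density of 8, should protect the product chromene from further hydride abstraction or direct anodic oxidation.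

Step 5
Reactants: 8 2,2-dimethyl-8-(3-methylbut-2-enyl)-2H-chromene-6-carbaldehyde
Product: 9 (3S,4S)-3,4-epoxy-2,2-dimethyl-8-(3-methylbut-2-enyl)chromane-6-carbaldehyde
Conditions: (S,S)-Mn(salen)Cl (chloro[(S,S)-N,N'-bis(3,5-di-tert-butylsalicylidene)cyclohexane-1,2-diaminato]manganese, trivalent manganese, 4 mol %), 4-phenylpyridine N-oxide (20 mol %), aq. NaOCl buffered to pH 11.3, CH2Cl2, 0 °C
Reagents that add atoms: sodium hypochlorite, [Na+].[O-]Cl
Why: Jacobsen–Katsuki epoxidation: the manganese-oxo species attacks a cis-disubstituted alkene conjugated to an arene much faster than an isolated trisubstituted alkene, because only the former passes through a stabilised benzylic radical; this preference over the prenyl group is to be confirmed on a small scale. The (S,S) catalyst is chosen because with 2,2-dimethylchromenes it delivers oxygen to the face that gives the (3S,4S) epoxide, which fixes C3'' and C4''.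

Step 6
Reactants: 9 (3S,4S)-3,4-epoxy-2,2-dimethyl-8-(3-methylbut-2-enyl)chromane-6-carbaldehyde
Product: 11 (3aS,9bS)-4,4-dimethyl-6-(3-methylbut-2-enyl)-2-oxo-3a,9b-dihydro-4H-[1,3]dioxolo[4,5-c]chromene-8-carbaldehyde (cis-fused cyclic carbonate), via trans-bromo carbonate salt 10 (not isolated)
Conditions: CO2 (10 bar), nBu4NBr (10 mol %), DMF, 80 °C
Reagents that add atoms: carbon dioxide, O=C=O
Why: Halide-catalysed cycloaddition of carbon dioxide to an epoxide: bromide opens the benzylic C4''–O bond with inversion, the C3'' alkoxide takes up CO2 to give 10, and the carbonate oxygen displaces bromide with a second inversion, so both C–O bonds end on the original face and the carbonate is cis-fused. C3'' is never touched.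

Step 7
Reactants: 11 cis-fused cyclic carbonate
Product: 12 (3S,4S)-3,4-dihydroxy-2,2-dimethyl-8-(3-methylbut-2-enyl)chromane-6-carbaldehyde
Conditions: K2CO3 (0.2 equiv), MeOH, 0 °C → rt
Reagents that add atoms: none
Why: Transesterification of the cyclic carbonate with methanol under mild base; cleavage occurs at the acyl–oxygen bonds, so both stereocentres keep their configuration.

Step 8
Reactants: 12 (3S,4S)-3,4-dihydroxy-2,2-dimethyl-8-(3-methylbut-2-enyl)chromane-6-carbaldehyde
Product: 13 (3aS,9bS)-2,2,4,4-tetramethyl-6-(3-methylbut-2-enyl)-3a,9b-dihydro-4H-[1,3]dioxolo[4,5-c]chromene-8-carbaldehyde (acetonide)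
Conditions: 2-methoxypropene, PPTS (5 mol %), CH2Cl2, 0 °C → rt
Reagents that add atoms: 2-methoxypropene, COC(C)=C
Why: Acid-catalysed acetal formation on the cis-1,2-diol; the weak acid at 0 °C should not ionise the benzylic C4''–O bond or hydrate the prenyl group, and any adduct at the formyl group reverts on aqueous work-up.

Step 9
Reactants: 13 acetonide aldehyde; 14 1-methoxy-1-(trimethylsilyloxy)ethene
Product: 15 methyl (3S)-3-[(3aS,9bS)-2,2,4,4-tetramethyl-6-(3-methylbut-2-enyl)-3a,9b-dihydro-4H-[1,3]dioxolo[4,5-c]chromen-8-yl]-3-(trimethylsilyloxy)propanoate
Conditions: 14 (1.5 equiv), Ti(OiPr)4 (2 mol %), (S)-2-[(3-bromo-5-tert-butyl-2-hydroxybenzylidene)amino]-2'-hydroxy-1,1'-binaphthyl (2 mol %), 3,5-di-tert-butylsalicylic acid (2 mol %), Et2O, −10 °C; pH 7 buffer work-up without desilylation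
Reagents that add atoms: none
Why: Catalytic enantioselective Mukaiyama aldol addition of an acetate-derived silyl ketene acetal: the chiral titanium Lewis acid binds the aldehyde and leaves one face open, and silyl transfer to the aldolate gives the trimethylsilyl ether directly. The new stereocentre (C2 of the flavanone) is set by the ligand; the ring D stereocentres are too remote to interfere.

Step 10
Reactants: 16 phloroglucinol
Product: 17 3,5-bis(methoxymethoxy)phenol
Conditions: MOMCl (2.0 equiv), iPr2NEt, DMF, 0 °C → rt
Reagents that add atoms: chloromethyl methyl ether, COCCl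
Why: O-Alkylation of the phenol with the reactive α-chloro ether; with two equivalents the bis-ether should be the main component of a statistical mixture and is separated from the mono- and tris-ethers. The low cost of 16 makes this acceptable.

Step 11
Reactants: 17 3,5-bis(methoxymethoxy)phenol
Product: 18 2-bromo-3,5-bis(methoxymethoxy)phenol
Conditions: NBS (1.0 equiv), CH2Cl2, −78 → 0 °C
Reagents that add atoms: N-bromosuccinimide, O=C1CCC(=O)N1Br
Why: Electrophilic aromatic bromination of a highly activated phenol at low temperature; the position ortho to the free hydroxyl (two equivalent sites) is expected to be favoured in a non-polar solvent, and any para isomer is removed by chromatography.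

Step 12
Reactants: 18 2-bromo-3,5-bis(methoxymethoxy)phenol
Product: 22 3,5-bis(methoxymethoxy)-2-(trimethylsilyl)phenyl trifluoromethanesulfonate, via aryl trimethylsilyl ether 19 (not isolated), via aryllithium 20 (not isolated), via lithium silylphenoxide 21 (not isolated)
Conditions: HMDS, THF, 65 °C, then evaporation; n-BuLi, THF, −78 °C; Tf2O, −78 °C
Reagents that add atoms: hexamethyldisilazane, C[Si](C)(C)N[Si](C)(C)C; trifluoromethanesulfonic anhydride, O=S(=O)(OS(=O)(=O)C(F)(F)F)C(F)(F)F
Why: Standard route to ortho-silylaryl triflates: O-silylation gives 19, bromine–lithium exchange gives 20, a 1,3 O→C silyl shift (retro-Brook rearrangement) gives the phenoxide 21, and O-triflation completes the aryne precursor. The methoxymethyl ethers tolerate n-BuLi at −78 °C.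

Step 13
Reactants: 15 methyl (3S)-3-aryl-3-(trimethylsilyloxy)propanoate; 22 3,5-bis(methoxymethoxy)-2-(trimethylsilyl)phenyl trifluoromethanesulfonate
Product: 26 (2S)-5,7-bis(methoxymethoxy)-2-[(3aS,9bS)-2,2,4,4-tetramethyl-6-(3-methylbut-2-enyl)-3a,9b-dihydro-4H-[1,3]dioxolo[4,5-c]chromen-8-yl]chroman-4-one, via cesium alkoxide 23 (not isolated), via aryne 24 (not isolated), via aryl cesium adduct 25 (not isolated)
Conditions: 22 (1.5 equiv), CsF (3 equiv), 18-crown-6, THF, 0 °C → rt
Reagents that add atoms: none
Why: Proposed new method: fluoride removes the trimethylsilyl group of 15 to give the naked alkoxide 23 and at the same time releases the aryne 24 from 22; 23 should add to the aryne carbon remote from the flanking alkoxy group, as 3-alkoxyarynes dictate, which places the carbanion of 25 between two oxygen-bearing carbons, and this aryl anion should attack the methyl ester in a 6-exo-trig acyl substitution that forms C4–C4a and closes ring C. The C2–O1 bond of the stereocentre is never broken, so the (S) configuration of 15 should be carried into 26 unchanged. The closest known reaction type is the fluoride-induced annulation of arynes with methyl salicylate to xanthones (phenoxide addition, then intramolecular acylation of the aryl anion); the use of an aliphatic β-silyloxy ester as a latent alkoxide is the untested element.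

Step 14
Reactants: 26 protected flavanone
Product: 27 (2S)-2-[(3S,4S)-3,4-dihydroxy-2,2-dimethyl-8-(3-methylbut-2-enyl)-3,4-dihydro-2H-chromen-6-yl]-5,7-dihydroxychroman-4-one
Conditions: 2 M aq. HCl, MeOH–THF, 40 °C
Reagents that add atoms: none
Why: Acid-catalysed cleavage of the two aryl methoxymethyl ethers and of the isopropylidene acetal; all three react through oxocarbenium ions at the acetal carbons, so no bond to a stereocentre is broken. Dilute acid at 40 °C is chosen to leave the benzylic C4''–O and C2–O1 bonds and the prenyl alkene intact.

## Compound list

1 | 3,5-dibromo-4-hydroxybenzaldehyde | O=Cc1cc(Br)c(O)c(Br)c1 | starting material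
2 | 2,6-dibromo-4-formylphenyl acetate | CC(=O)Oc1c(Br)cc(C=O)cc1Br | intermediate
3 | tributyl(3-methylbut-2-enyl)stannane | CC(C)=CC[Sn](CCCC)(CCCC)CCCC | starting material
4 | 2-bromo-4-formyl-6-(3-methylbut-2-enyl)phenyl acetate (formed in situ) | CC(=O)Oc1c(Br)cc(C=O)cc1CC=C(C)C | intermediate
5 | 4-formyl-2,6-bis(3-methylbut-2-enyl)phenyl acetate | CC(=O)Oc1c(CC=C(C)C)cc(C=O)cc1CC=C(C)C | intermediate
6 | 4-hydroxy-3,5-bis(3-methylbut-2-enyl)benzaldehyde | CC(C)=CCc1cc(C=O)cc(CC=C(C)C)c1O | intermediate
7 | (3Z)-3-(3-methylbut-2-enylidene)-5-(3-methylbut-2-enyl)-4-oxocyclohexa-1,5-diene-1-carbaldehyde, vinyl ortho-quinone methide (formed in situ) | O=C1C(CC=C(C)C)=CC(C=O)=C/C1=C/C=C(C)C | intermediate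
8 | 2,2-dimethyl-8-(3-methylbut-2-enyl)-2H-chromene-6-carbaldehyde | CC(C)=CCc1cc(C=O)cc2c1OC(C)(C)C=C2 | intermediate
9 | (3S,4S)-3,4-epoxy-2,2-dimethyl-8-(3-methylbut-2-enyl)chromane-6-carbaldehyde | CC(C)=CCc1cc(C=O)cc2c1OC(C)(C)[C@H]3O[C@@H]23 | intermediate
10 | tetrabutylammonium (3R,4R)-4-bromo-6-formyl-2,2-dimethyl-8-(3-methylbut-2-enyl)chroman-3-yl carbonate, trans (formed in situ) | CC(C)=CCc1cc(C=O)cc2c1OC(C)(C)[C@@H](OC(=O)[O-])[C@@H]2Br.CCCC[N+](CCCC)(CCCC)CCCC | intermediate
11 | (3aS,9bS)-4,4-dimethyl-6-(3-methylbut-2-enyl)-2-oxo-3a,9b-dihydro-4H-[1,3]dioxolo[4,5-c]chromene-8-carbaldehyde (cis-fused carbonate) | CC(C)=CCc1cc(C=O)cc2c1OC(C)(C)[C@@H](OC(=O)O3)[C@H]23 | intermediate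
12 | (3S,4S)-3,4-dihydroxy-2,2-dimethyl-8-(3-methylbut-2-enyl)chromane-6-carbaldehyde (cis-diol) | CC(C)=CCc1cc(C=O)cc2c1OC(C)(C)[C@@H](O)[C@H]2O | intermediate
13 | (3aS,9bS)-2,2,4,4-tetramethyl-6-(3-methylbut-2-enyl)-3a,9b-dihydro-4H-[1,3]dioxolo[4,5-c]chromene-8-carbaldehyde (acetonide) | CC(C)=CCc1cc(C=O)cc2c1OC(C)(C)[C@@H](OC(C)(C)O3)[C@H]23 | intermediate
14 | 1-methoxy-1-(trimethylsilyloxy)ethene | C=C(OC)O[Si](C)(C)C | starting material
15 | methyl (3S)-3-[(3aS,9bS)-2,2,4,4-tetramethyl-6-(3-methylbut-2-enyl)-3a,9b-dihydro-4H-[1,3]dioxolo[4,5-c]chromen-8-yl]-3-(trimethylsilyloxy)propanoate | CC(C)=CCc1cc([C@@H](O[Si](C)(C)C)CC(=O)OC)cc2c1OC(C)(C)[C@@H](OC(C)(C)O3)[C@H]23 | intermediate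
16 | phloroglucinol | Oc1cc(O)cc(O)c1 | starting material
17 | 3,5-bis(methoxymethoxy)phenol | COCOc1cc(O)cc(OCOC)c1 | intermediate
18 | 2-bromo-3,5-bis(methoxymethoxy)phenol | COCOc1cc(O)c(Br)c(OCOC)c1 | intermediate
19 | [2-bromo-3,5-bis(methoxymethoxy)phenoxy]trimethylsilane (formed in situ) | COCOc1cc(O[Si](C)(C)C)c(Br)c(OCOC)c1 | intermediate
20 | [2,4-bis(methoxymethoxy)-6-(trimethylsilyloxy)phenyl]lithium (formed in situ) | COCOc1cc(O[Si](C)(C)C)c([Li])c(OCOC)c1 | intermediate
21 | lithium 3,5-bis(methoxymethoxy)-2-(trimethylsilyl)phenoxide (formed in situ) | COCOc1cc([O-])c([Si](C)(C)C)c(OCOC)c1.[Li+] | intermediate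
22 | 3,5-bis(methoxymethoxy)-2-(trimethylsilyl)phenyl trifluoromethanesulfonate | COCOc1cc(OS(=O)(=O)C(F)(F)F)c([Si](C)(C)C)c(OCOC)c1 | intermediate
23 | cesium (1S)-3-methoxy-3-oxo-1-[(3aS,9bS)-2,2,4,4-tetramethyl-6-(3-methylbut-2-enyl)-3a,9b-dihydro-4H-[1,3]dioxolo[4,5-c]chromen-8-yl]propan-1-olate (formed in situ) | CC(C)=CCc1cc([C@@H]([O-])CC(=O)OC)cc2c1OC(C)(C)[C@@H](OC(C)(C)O3)[C@H]23.[Cs+] | intermediate
24 | 3,5-bis(methoxymethoxy)benzyne (formed in situ) | COCOC1=CC(OCOC)=CC#C1 | intermediate
25 | cesium 2-{(1S)-3-methoxy-3-oxo-1-arylpropoxy}-4,6-bis(methoxymethoxy)benzenide, aryl as in 23 (formed in situ) | CC(C)=CCc1cc([C@@H](Oc3cc(OCOC)cc(OCOC)[c-]3)CC(=O)OC)cc2c1OC(C)(C)[C@@H](OC(C)(C)O3)[C@H]23.[Cs+] | intermediate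
26 | (2S)-5,7-bis(methoxymethoxy)-2-[(3aS,9bS)-2,2,4,4-tetramethyl-6-(3-methylbut-2-enyl)-3a,9b-dihydro-4H-[1,3]dioxolo[4,5-c]chromen-8-yl]chroman-4-one | CC(C)=CCc1cc([C@@H]2CC(=O)c3c(OCOC)cc(OCOC)cc3O2)cc2c1OC(C)(C)[C@@H](OC(C)(C)O3)[C@H]23 | intermediate
27 | (2S)-2-[(3S,4S)-3,4-dihydroxy-2,2-dimethyl-8-(3-methylbut-2-enyl)-3,4-dihydro-2H-chromen-6-yl]-5,7-dihydroxychroman-4-one | CC(C)=CCc1cc([C@@H]2CC(=O)c3c(O)cc(O)cc3O2)cc2c1OC(C)(C)[C@@H](O)[C@H]2O | target

## Step count and least certain steps

Total: 14 steps. Longest linear sequence: 11 steps (steps 1 to 9, 13 and 14); the aryne precursor branch is 3 steps (10 to 12).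

**Step 13 (annulation, proposed new method).** Three processes are most likely to go wrong. The aryl anion of 25 may be quenched by proton transfer from the ester α-CH2 before it acylates, followed by β-elimination of the aryloxide. The alkoxide 23 may fragment by retro-aldol reaction, which the electron-rich aryl group makes easier. The methoxide set free may open ring C of the product reversibly through the chalcone and erode the C2 configuration. The fallback uses known chemistry, sets out from 13 and comes back at 26. Claisen–Schmidt condensation of 13 with commercial 1-[2-hydroxy-4,6-bis(methoxymethoxy)phenyl]ethanone (KOH, EtOH, rt) would give the (E)-2'-hydroxychalcone F1. Base-mediated intramolecular oxa-Michael addition (NaOAc, EtOH, reflux) would close ring C to 26 together with its (2R) epimer F2. The two are diastereomers because of the ring D stereocentres and would be separated by preparative HPLC on a chiral stationary phase, with F2 returned to the equilibration. Stereocontrol at C2 is given up in exchange for certainty of ring closure.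

**Step 4 (key step).** Hydride abstraction from a phenol deactivated by a para-formyl group may be slow, so the catalytic cycle may stall while DDQ is lost to side reactions. Acid built up in the anolyte may instead drive Markovnikov addition of the phenol across a prenyl double bond, and direct anodic oxidation of the phenol may compete if the potential drifts upward. Stoichiometric DDQ in hot benzene or dioxane is the obvious first variation. The fallback that changes the approach sets out from 6 and comes back at 8. Electrophilic selenocyclisation with PhSeCl (CH2Cl2, −78 °C) would engage either of the two equivalent prenyl groups in a 6-endo closure to give racemic 2,2-dimethyl-8-(3-methylbut-2-enyl)-3-(phenylselanyl)chromane-6-carbaldehyde F3. Oxidation at low temperature (mCPBA, −78 °C, then iPr2NH, rt) would give the selenoxide F4, whose syn-elimination can only run toward the benzylic C4'' and so delivers 8.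

**Step 5 (epoxidation).** Oxygen transfer to the isolated prenyl alkene or attack of hypochlorite on the formyl group may compete with epoxidation of the chromene alkene, and the C8 prenyl group next to the ring oxygen may lower facial selectivity. The strategy leaves a prenyl alkene in every substrate of this step, so the fallback can only change the oxidant family; it sets out from 8 and comes back at 9. The same epoxide would be sought with a dimeric [Ti(μ-O)(salalen)]2 complex and aqueous H2O2 (CH2Cl2, rt). This closed-shell titanium-peroxo oxidant accepts cis-disubstituted conjugated alkenes, is expected to leave trisubstituted alkenes largely untouched and contains no chlorine. The ligand enantiomer would be chosen to give the (3S,4S) epoxide.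

**Step 9 (aldol).** Face discrimination on an electron-rich, slowly reacting aryl aldehyde may be insufficient or of the opposite sense, and the silyl ether may be lost on isolation. The fallback sets out from 13 and comes back at 15. The magnesium enolate of (S)-2-hydroxy-1,2,2-triphenylethyl acetate (LDA, THF, then MgBr2, −115 °C) is an auxiliary-controlled acetate enolate whose (R) form gives (R)-3-hydroxy acids. It would add to 13 to give the (3S)-hydroxy ester of the auxiliary F5, which can be enriched by crystallisation. Methanolysis (K2CO3, MeOH) would give the methyl (3S)-3-hydroxy ester F6 and return the auxiliary diol, and silylation (TMSCl, imidazole, CH2Cl2) would give 15.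

**Step 14 (deprotection).** Acid-promoted ionisation of the benzylic C4''–O bond may cause epimerisation to the trans-diol or exchange with methanol; ionisation of C2–O1 and Markovnikov addition to the prenyl alkene are further risks. The fallback separates the two deprotections; it sets out from 26 and comes back at 27. The aryl methoxymethyl ethers would first be removed under non-protic conditions (TMSOTf, 2,2'-bipyridyl, CH2Cl2, 0 °C; then H2O) to give the acetonide of the target F7, in which the acetal still shields C4''. The acetonide would then be hydrolysed with 80 % aqueous AcOH at 40 °C, which is too weak to ionise a benzylic alcohol.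

Further compounds

F1 | step 13 | (E)-1-[2-hydroxy-4,6-bis(methoxymethoxy)phenyl]-3-[(3aS,9bS)-2,2,4,4-tetramethyl-6-(3-methylbut-2-enyl)-3a,9b-dihydro-4H-[1,3]dioxolo[4,5-c]chromen-8-yl]prop-2-en-1-one | CC(C)=CCc1cc(/C=C/C(=O)c3c(O)cc(OCOC)cc3OCOC)cc2c1OC(C)(C)[C@@H](OC(C)(C)O3)[C@H]23
F2 | step 13 | (2R)-5,7-bis(methoxymethoxy)-2-[(3aS,9bS)-2,2,4,4-tetramethyl-6-(3-methylbut-2-enyl)-3a,9b-dihydro-4H-[1,3]dioxolo[4,5-c]chromen-8-yl]chroman-4-one | CC(C)=CCc1cc([C@H]2CC(=O)c3c(OCOC)cc(OCOC)cc3O2)cc2c1OC(C)(C)[C@@H](OC(C)(C)O3)[C@H]23
F3 | step 4 | 2,2-dimethyl-8-(3-methylbut-2-enyl)-3-(phenylselanyl)chromane-6-carbaldehyde (racemic) | CC(C)=CCc1cc(C=O)cc2c1OC(C)(C)C([Se]c3ccccc3)C2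
F4 | step 4 | 2,2-dimethyl-8-(3-methylbut-2-enyl)-3-(phenylseleninyl)chromane-6-carbaldehyde | CC(C)=CCc1cc(C=O)cc2c1OC(C)(C)C([Se](=O)c3ccccc3)C2
F0 | step 5 | none | none
F5 | step 9 | (1S)-2-hydroxy-1,2,2-triphenylethyl (3S)-3-hydroxy-3-[(3aS,9bS)-2,2,4,4-tetramethyl-6-(3-methylbut-2-enyl)-3a,9b-dihydro-4H-[1,3]dioxolo[4,5-c]chromen-8-yl]propanoate | CC(C)=CCc1cc([C@@H](O)CC(=O)O[C@@H](c3ccccc3)C(O)(c3ccccc3)c3ccccc3)cc2c1OC(C)(C)[C@@H](OC(C)(C)O3)[C@H]23
F6 | step 9 | methyl (3S)-3-hydroxy-3-[(3aS,9bS)-2,2,4,4-tetramethyl-6-(3-methylbut-2-enyl)-3a,9b-dihydro-4H-[1,3]dioxolo[4,5-c]chromen-8-yl]propanoate | CC(C)=CCc1cc([C@@H](O)CC(=O)OC)cc2c1OC(C)(C)[C@@H](OC(C)(C)O3)[C@H]23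
F7 | step 14 | (2S)-5,7-dihydroxy-2-[(3aS,9bS)-2,2,4,4-tetramethyl-6-(3-methylbut-2-enyl)-3a,9b-dihydro-4H-[1,3]dioxolo[4,5-c]chromen-8-yl]chroman-4-one | CC(C)=CCc1cc([C@@H]2CC(=O)c3c(O)cc(O)cc3O2)cc2c1OC(C)(C)[C@@H](OC(C)(C)O3)[C@H]23
A1 | alternative 1 | (2S)-4-(tert-butyldimethylsilyloxy)-5,7-bis(methoxymethoxy)-2-[(3aS,9bS)-2,2,4,4-tetramethyl-6-(3-methylbut-2-enyl)-3a,9b-dihydro-4H-[1,3]dioxolo[4,5-c]chromen-8-yl]-2H-chromene | CC(C)=CCc1cc([C@@H]2C=C(O[Si](C)(C)C(C)(C)C)c3c(OCOC)cc(OCOC)cc3O2)cc2c1OC(C)(C)[C@@H](OC(C)(C)O3)[C@H]23
A2 | alternative 1 | tert-butyldimethylsilyl enol ether of 1-{2-[(1S)-1-aryl-prop-2-enyloxy]-4,6-bis(methoxymethoxy)phenyl}ethanone, aryl = (3aS,9bS)-2,2,4,4-tetramethyl-6-(3-methylbut-2-enyl)-3a,9b-dihydro-4H-[1,3]dioxolo[4,5-c]chromen-8-yl | CC(C)=CCc1cc([C@H](C=C)Oc3cc(OCOC)cc(OCOC)c3C(=C)O[Si](C)(C)C(C)(C)C)cc2c1OC(C)(C)[C@@H](OC(C)(C)O3)[C@H]23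
A3 | alternative 2 | (3R)-6-chloro-3-hydroxy-2,2-dimethyl-8-(3-methylbut-2-enyl)chroman-4-one | CC(C)=CCc1cc(Cl)cc2c1OC(C)(C)[C@@H](O)C2=O
A4 | alternative 2 | 2-[4-chloro-2-formyl-6-(3-methylbut-2-enyl)phenoxy]-2-methylpropanal | CC(C)=CCc1cc(Cl)cc(C=O)c1OC(C)(C)C=O
A5 | alternative 3 | (2S)-5,7-bis(tert-butyldimethylsilyloxy)-2-[(3aS,9bS)-2,2,4,4-tetramethyl-6-(3-methylbut-2-enyl)-3a,9b-dihydro-4H-[1,3]dioxolo[4,5-c]chromen-8-yl]chroman-4-one | CC(C)=CCc1cc([C@@H]2CC(=O)c3c(O[Si](C)(C)C(C)(C)C)cc(O[Si](C)(C)C(C)(C)C)cc3O2)cc2c1OC(C)(C)[C@@H](OC(C)(C)O3)[C@H]23
A6 | alternative 3 | 2-diazo-1-{2,4-bis(tert-butyldimethylsilyloxy)-6-[((3aS,9bS)-2,2,4,4-tetramethyl-6-(3-methylbut-2-enyl)-3a,9b-dihydro-4H-[1,3]dioxolo[4,5-c]chromen-8-yl)methoxy]phenyl}ethanone | CC(C)=CCc1cc(COc3cc(O[Si](C)(C)C(C)(C)C)cc(O[Si](C)(C)C(C)(C)C)c3C(=O)C=[N+]=[N-])cc2c1OC(C)(C)[C@@H](OC(C)(C)O3)[C@H]23
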